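**Plan**
- Cuts, in retrosynthetic order: the O6–geranyl ether; the 4-acetate and two silyl ethers; the cis-(3R,4R) hydroxy lactone back to racemic 3-methylisochromane-1,4-dione; then the lactone ring (C1, O2, C3, C4, C4a, C8a) at C1–C8a and C3–C4.
- Enabling feature: ring carbon C8a and benzylic C4 are 1,3-related through C4a on the fully substituted benzene ring, and C4 sits at a carbonyl oxidation level. With Br on C8a and C4 masked as a 1,3-dithiane, the arene is a latent 1,3-dinucleophile (aryl anion plus acyl-anion equivalent, polarity reversal at C4).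
- Its partner is the 1,3-dielectrophile ClC(=O)–O–CHCl–CH3, which already holds C1–O2–C3 and the methyl group.
- Forward: the benzene ring is bought; O8 comes from a Baeyer–Villiger oxidation and C4 from ortho-lithiation/formylation. The [3+3] annulation then closes the lactone ring, the dithiane (temporary spiro ring) is removed, and reduction, acetylation, desilylation and geranylation follow.
- Stereochemistry: C3 is epimerisable next to the C4 ketone, so one asymmetric transfer hydrogenation with dynamic kinetic resolution sets C4 (catalyst control) and C3 (cis, ring control) together.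

Key step: step 6

Remark: isochromanone numbering is used throughout (C1 lactone carbonyl, O2, C3, C4, C4a, C5–C8, C8a). 1-Chloroethyl chloroformate is used as the commercial racemate, which is immaterial because C3 is set in step 8.

**Route**

Step 1
Reactants: 1 2-bromo-5-hydroxy-4-methoxybenzaldehyde
Product: 2 2-bromo-4-methoxy-5-[(triisopropylsilyl)oxy]benzaldehyde
Conditions: iPr3SiCl, imidazole, DMF, rt
Reagents that add atoms: triisopropylsilyl chloride CC(C)[Si](Cl)(C(C)C)C(C)C
Why: Standard silylation of the only free phenol (the later O6); the triisopropylsilyl ether survives peracid, lithium amide, alkyllithium and BF3/thiol conditions and does not direct ortho-lithiation.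

Step 2
Reactants: 2 2-bromo-4-methoxy-5-[(triisopropylsilyl)oxy]benzaldehyde
Product: 4 2-bromo-4-methoxy-5-[(triisopropylsilyl)oxy]phenol, via aryl formate 3 (not isolated)
Conditions: mCPBA, CH2Cl2, 0 °C to rt; then Et3N (cat.), MeOH, 0 °C
Reagents that add atoms: 3-chloroperoxybenzoic acid O=C(OO)c1cccc(Cl)c1
Why: Baeyer–Villiger (Dakin-type) oxidation in which the electron-rich aryl group, para to OMe, migrates to oxygen; mild methanolysis of the formate frees the phenol that becomes O8, ortho to the bromine on the future C8a.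

Step 3
Reactants: 4 2-bromo-4-methoxy-5-[(triisopropylsilyl)oxy]phenol
Product: 5 1-bromo-5-methoxy-2,4-bis[(triisopropylsilyl)oxy]benzene
Conditions: iPr3SiCl, imidazole, DMF, 40 °C
Reagents that add atoms: triisopropylsilyl chloride CC(C)[Si](Cl)(C(C)C)C(C)C
Why: Silylation of the second phenol leaves a substrate whose only acidified ring C–H lies between Br and OMe.

Step 4
Reactants: 5 1-bromo-5-methoxy-2,4-bis[(triisopropylsilyl)oxy]benzene
Product: 7 2-bromo-6-methoxy-3,5-bis[(triisopropylsilyl)oxy]benzaldehyde, via ortho-bromoaryllithium 6 (not isolated)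
Conditions: LiN(iPr)2, THF, −78 °C; DMF, −78 °C; then 1 M HCl
Reagents that add atoms: N,N-dimethylformamide CN(C)C=O
Why: Directed ortho-lithiation by a lithium amide should take the ring proton flanked by Br and OMe (the other ring H sits between two bulky, non-coordinating silyl ethers), and formylation at −78 °C, below the temperature of LiBr loss from the aryllithium, installs C4.

Step 5
Reactants: 7 2-bromo-6-methoxy-3,5-bis[(triisopropylsilyl)oxy]benzaldehyde
Product: 8 2-{2-bromo-6-methoxy-3,5-bis[(triisopropylsilyl)oxy]phenyl}-1,3-dithiane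
Conditions: HS(CH2)3SH, BF3·OEt2 (0.3 equiv), CH2Cl2, 0 °C to rt
Reagents that add atoms: propane-1,3-dithiol SCCCS
Why: Lewis-acid-catalysed dithioacetalisation turns the C4 aldehyde into a 1,3-dithiane, the acyl-anion equivalent (Corey–Seebach umpolung) and temporary ring that the annulation needs.

Step 6
Reactants: 8 2-{2-bromo-6-methoxy-3,5-bis[(triisopropylsilyl)oxy]phenyl}-1,3-dithiane; 9 1-chloroethyl chloroformate (racemic)
Product: 13 (±)-5-methoxy-3-methyl-6,8-bis[(triisopropylsilyl)oxy]spiro[isochromane-4,2'-[1,3]dithian]-1-one, via aryllithium 10 (not isolated), via 1-chloroethyl ester 11 (not isolated), via 2-lithiodithiane 12 (not isolated)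
Conditions: t-BuLi (2 equiv), THF, −90 °C; 9 (1.05 equiv), −90 to −78 °C; LiN(iPr)2 (1.3 equiv), −78 to −20 °C
Reagents that add atoms: none
Why: Proposed new method: t-BuLi exchanges the bromine on C8a for lithium at −90 °C (faster than removal of the weakly acidic dithiane proton), the aryllithium is acylated at the acid-chloride carbon of 9 to make C1–C8a, and LiN(iPr)2 then lithiates the dithiane carbon C4, which displaces chloride from the α-chloroalkyl ester carbon C3 to make C3–C4, so that the arene acts as a 1,3-dinucleophile toward a C1–O2–C3 1,3-dielectrophile. The closest known reaction types are the acylation of aryllithiums by chloroformates, the Corey–Seebach alkylation of 2-aryl-2-lithio-1,3-dithianes with alkyl halides and α-chloro ethers, and the substitution of 1-chloroethyl esters and carbonates by soft nucleophiles; their combination into one [3+3] annulation has no direct precedent. The δ-lactone ring is closed by C–C bond formation in a 6-exo-tet alkylation with the C1–O2 ester bond already in place, so the five-membered phthalide that a hydroxy-acid lactonisation could give cannot form. C3 is created without control on purpose, since it becomes epimerisable next to the C4 ketone and is set together with C4 in step 8, and the spiro carbon C4 is not stereogenic. The step needs chemoselectivity at each stage (acyl chloride before alkyl chloride for the hard aryllithium, deprotonation of the dithiane before E2 loss of HCl, ring closure at C3 as the only ring size within reach), which the hard/soft match, the shielding of C7–H by two bulky silyl ethers, the use of t-BuLi (no alkyl bromide is left to compete) and the intramolecularity should secure.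

Step 7
Reactants: 13 (±)-5-methoxy-3-methyl-6,8-bis[(triisopropylsilyl)oxy]spiro[isochromane-4,2'-[1,3]dithian]-1-one
Product: 14 (±)-5-methoxy-3-methyl-6,8-bis[(triisopropylsilyl)oxy]isochromane-1,4-dione
Conditions: PhI(OCOCF3)2, MeCN/H2O (9:1), 0 °C
Reagents that add atoms: water O
Why: Oxidative dithiane hydrolysis with a hypervalent iodine reagent (sulfur oxidation, thionium ion, capture by water) should unmask the C4 ketone under mildly acidic conditions that spare the lactone and the aryl silyl ethers.

Step 8
Reactants: 14 (±)-5-methoxy-3-methyl-6,8-bis[(triisopropylsilyl)oxy]isochromane-1,4-dione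
Product: 15 (3R,4R)-4-hydroxy-5-methoxy-3-methyl-6,8-bis[(triisopropylsilyl)oxy]isochroman-1-one
Conditions: RuCl[(S,S)-TsDPEN](p-cymene) (2 mol %), HCO2H/Et3N (5:2), CH2Cl2, 30 °C
Reagents that add atoms: none
Why: Asymmetric transfer hydrogenation with dynamic kinetic resolution (Noyori–Ikariya type): C3–H epimerises through the enol (a 4-hydroxyisocoumarin) faster than reduction, the (S,S)-catalyst should fix the hydride face at C4 (4R by the aryl ketone model, the sense that turns benzil into (R,R)-hydrobenzoin), and the epimer that takes hydride anti to the 3-methyl group reacts faster, which gives the cis (3R,4R) alcohol.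

Step 9
Reactants: 15 (3R,4R)-4-hydroxy-5-methoxy-3-methyl-6,8-bis[(triisopropylsilyl)oxy]isochroman-1-one
Product: 16 (3R,4R)-5-methoxy-3-methyl-1-oxo-6,8-bis[(triisopropylsilyl)oxy]isochroman-4-yl acetate
Conditions: Ac2O, pyridine, DMAP (cat.), CH2Cl2, 0 °C to rt
Reagents that add atoms: acetic anhydride CC(=O)OC(C)=O
Why: DMAP-catalysed acylation of the hindered secondary benzylic alcohol with retention (no bond to C4 is broken), done at once so that the free 4-OH cannot migrate the lactone acyl group to a phthalide.

Step 10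
Reactants: 16 (3R,4R)-5-methoxy-3-methyl-1-oxo-6,8-bis[(triisopropylsilyl)oxy]isochroman-4-yl acetate
Product: 17 (3R,4R)-6,8-dihydroxy-5-methoxy-3-methyl-1-oxoisochroman-4-yl acetate
Conditions: Bu4NF, AcOH, THF, 0 °C
Reagents that add atoms: none
Why: Fluoride cleaves both aryl Si–O bonds, and buffering with acetic acid keeps the phenols protonated so that the acetate and the lactone are not attacked; neither phenol is ortho or para to the benzylic carbon, so no quinone methide can form.

Step 11
Reactants: 17 (3R,4R)-6,8-dihydroxy-5-methoxy-3-methyl-1-oxoisochroman-4-yl acetate; 18 geranyl bromide, (2E)-1-bromo-3,7-dimethylocta-2,6-diene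
Product: 19 (3R,4R)-6-{[(2E)-3,7-dimethylocta-2,6-dien-1-yl]oxy}-8-hydroxy-5-methoxy-3-methyl-1-oxoisochroman-4-yl acetate (CNP0251645.2)
Conditions: 18 (1.05 equiv), K2CO3 (1.1 equiv), acetone, rt
Reagents that add atoms: none
Why: Williamson etherification in which the 8-OH is held in a hydrogen bond to the lactone carbonyl and is the less acidic phenol, so one equivalent of weak base should alkylate the 6-OH (para to C8a) by SN2 with the (E)-allylic geometry kept.

**Compound list**
1 | 2-bromo-5-hydroxy-4-methoxybenzaldehyde | O=Cc1cc(O)c(OC)cc1Br | starting material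
2 | 2-bromo-4-methoxy-5-[(triisopropylsilyl)oxy]benzaldehyde | O=Cc1cc(O[Si](C(C)C)(C(C)C)C(C)C)c(OC)cc1Br | intermediate
3 | 2-bromo-4-methoxy-5-[(triisopropylsilyl)oxy]phenyl formate | O=COc1cc(O[Si](C(C)C)(C(C)C)C(C)C)c(OC)cc1Br | intermediate
4 | 2-bromo-4-methoxy-5-[(triisopropylsilyl)oxy]phenol | Oc1cc(O[Si](C(C)C)(C(C)C)C(C)C)c(OC)cc1Br | intermediate
5 | 1-bromo-5-methoxy-2,4-bis[(triisopropylsilyl)oxy]benzene | COc1cc(Br)c(O[Si](C(C)C)(C(C)C)C(C)C)cc1O[Si](C(C)C)(C(C)C)C(C)C | intermediate
6 | 2-bromo-6-methoxy-3,5-bis[(triisopropylsilyl)oxy]phenyllithium | [Li]c1c(Br)c(O[Si](C(C)C)(C(C)C)C(C)C)cc(O[Si](C(C)C)(C(C)C)C(C)C)c1OC | intermediate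
7 | 2-bromo-6-methoxy-3,5-bis[(triisopropylsilyl)oxy]benzaldehyde | O=Cc1c(Br)c(O[Si](C(C)C)(C(C)C)C(C)C)cc(O[Si](C(C)C)(C(C)C)C(C)C)c1OC | intermediate
8 | 2-{2-bromo-6-methoxy-3,5-bis[(triisopropylsilyl)oxy]phenyl}-1,3-dithiane | COc1c(C2SCCCS2)c(Br)c(O[Si](C(C)C)(C(C)C)C(C)C)cc1O[Si](C(C)C)(C(C)C)C(C)C | intermediate
9 | 1-chloroethyl chloroformate (racemic) | CC(Cl)OC(Cl)=O | starting material
10 | 2-(1,3-dithian-2-yl)-3-methoxy-4,6-bis[(triisopropylsilyl)oxy]phenyllithium | COc1c(C2SCCCS2)c([Li])c(O[Si](C(C)C)(C(C)C)C(C)C)cc1O[Si](C(C)C)(C(C)C)C(C)C | intermediate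
11 | 1-chloroethyl 2-(1,3-dithian-2-yl)-3-methoxy-4,6-bis[(triisopropylsilyl)oxy]benzoate | COc1c(C2SCCCS2)c(C(=O)OC(C)Cl)c(O[Si](C(C)C)(C(C)C)C(C)C)cc1O[Si](C(C)C)(C(C)C)C(C)C | intermediate
12 | 1-chloroethyl 2-(2-lithio-1,3-dithian-2-yl)-3-methoxy-4,6-bis[(triisopropylsilyl)oxy]benzoate | COc1c(C2([Li])SCCCS2)c(C(=O)OC(C)Cl)c(O[Si](C(C)C)(C(C)C)C(C)C)cc1O[Si](C(C)C)(C(C)C)C(C)C | intermediate
13 | (±)-5-methoxy-3-methyl-6,8-bis[(triisopropylsilyl)oxy]spiro[isochromane-4,2'-[1,3]dithian]-1-one | COc1c(O[Si](C(C)C)(C(C)C)C(C)C)cc(O[Si](C(C)C)(C(C)C)C(C)C)c2c1C3(SCCCS3)C(C)OC2=O | intermediate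
14 | (±)-5-methoxy-3-methyl-6,8-bis[(triisopropylsilyl)oxy]isochromane-1,4-dione | COc1c(O[Si](C(C)C)(C(C)C)C(C)C)cc(O[Si](C(C)C)(C(C)C)C(C)C)c2c1C(=O)C(C)OC2=O | intermediate
15 | (3R,4R)-4-hydroxy-5-methoxy-3-methyl-6,8-bis[(triisopropylsilyl)oxy]isochroman-1-one | COc1c(O[Si](C(C)C)(C(C)C)C(C)C)cc(O[Si](C(C)C)(C(C)C)C(C)C)c2c1[C@@H](O)[C@@H](C)OC2=O | intermediate
16 | (3R,4R)-5-methoxy-3-methyl-1-oxo-6,8-bis[(triisopropylsilyl)oxy]isochroman-4-yl acetate | COc1c(O[Si](C(C)C)(C(C)C)C(C)C)cc(O[Si](C(C)C)(C(C)C)C(C)C)c2c1[C@@H](OC(C)=O)[C@@H](C)OC2=O | intermediate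
17 | (3R,4R)-6,8-dihydroxy-5-methoxy-3-methyl-1-oxoisochroman-4-yl acetate | COc1c(O)cc(O)c2c1[C@@H](OC(C)=O)[C@@H](C)OC2=O | intermediate
18 | geranyl bromide, (2E)-1-bromo-3,7-dimethylocta-2,6-diene | CC(C)=CCC/C(C)=C/CBr | starting material
19 | (3R,4R)-6-{[(2E)-3,7-dimethylocta-2,6-dien-1-yl]oxy}-8-hydroxy-5-methoxy-3-methyl-1-oxoisochroman-4-yl acetate | COc1c(OC/C=C(\C)CCC=C(C)C)cc(O)c2c1[C@@H](OC(C)=O)[C@@H](C)OC2=O | target

**Totals**
Total steps: 11. Longest linear sequence: 11 steps (1 to 19); 9 and 18 are purchased.

**Steps most likely to fail**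

1. Step 6 (Proposed new method).
- What may go wrong: deprotonation of the dithiane or silyl migration from O8 to C8a competing with the halogen–lithium exchange; attack of the aryllithium at the alkyl chloride; base-induced loss of HCl from the 1-chloroethyl ester to a vinyl ester; slow ring closure, because the ester must adopt the lactone-like conformation and the new bond joins a fully substituted carbanion to a secondary carbon.
- Fallback (known chemistry, the two bonds made in separate operations): the fallback sets out from 8. Bromine–lithium exchange with n-BuLi (THF, −90 °C) and carboxylation with CO2 give 2-(1,3-dithian-2-yl)-3-methoxy-4,6-bis[(triisopropylsilyl)oxy]benzoic acid F1. Its dianion (n-BuLi, 2.2 equiv, −40 °C; carboxylate plus 2-lithiodithiane) adds acetaldehyde in a Corey–Seebach addition to give 2-[2-(1-hydroxyethyl)-1,3-dithian-2-yl]-3-methoxy-4,6-bis[(triisopropylsilyl)oxy]benzoic acid F2. Acid-catalysed lactonisation (TsOH, toluene, 60 °C), for which only one hydroxyl is available, comes back to the route at 13.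

2. Step 8.
- What may go wrong: slow hydride transfer to a ketone flanked by the peri methoxy group, epimerisation at C3 that does not keep pace with reduction, or base-induced acyl migration of the product to the five-membered phthalide.
- Fallback: the fallback sets out from 14 and uses an enzymatic dynamic kinetic resolution with an NADPH-dependent ketoreductase (alcohol dehydrogenase class), glucose/glucose dehydrogenase cofactor recycling, phosphate buffer (pH 7)/DMSO, with a (4R)-selective enzyme chosen from a panel. The C3 epimers interconvert through the enol at this pH without added base. It comes back to the route at 15 and makes no new compound (F0).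

3. Step 7.
- What may go wrong: oxidation of the electron-rich arene or α-hydroxylation of the enolisable dione by the iodine reagent, or incomplete hydrolysis of the hindered spiro dithiane.
- Fallback: the fallback sets out from 13. Chemoselective oxidation of one sulfur with NaIO4 (MeOH/H2O, 0 °C) gives (±)-5-methoxy-3-methyl-6,8-bis[(triisopropylsilyl)oxy]spiro[isochromane-4,2'-[1,3]dithian]-1-one 1'-oxide F3. Dilute HCl in aqueous MeCN hydrolyses it with a sulfenic acid as leaving group and no free oxidant present, and the route is rejoined at 14.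

**Further compounds**
F1 | step 6 | 2-(1,3-dithian-2-yl)-3-methoxy-4,6-bis[(triisopropylsilyl)oxy]benzoic acid | COc1c(C2SCCCS2)c(C(=O)O)c(O[Si](C(C)C)(C(C)C)C(C)C)cc1O[Si](C(C)C)(C(C)C)C(C)C
F2 | step 6 | 2-[2-(1-hydroxyethyl)-1,3-dithian-2-yl]-3-methoxy-4,6-bis[(triisopropylsilyl)oxy]benzoic acid | COc1c(C2(C(C)O)SCCCS2)c(C(=O)O)c(O[Si](C(C)C)(C(C)C)C(C)C)cc1O[Si](C(C)C)(C(C)C)C(C)C
F0 | step 8 | none | none
F3 | step 7 | (±)-5-methoxy-3-methyl-6,8-bis[(triisopropylsilyl)oxy]spiro[isochromane-4,2'-[1,3]dithian]-1-one 1'-oxide | COc1c(O[Si](C(C)C)(C(C)C)C(C)C)cc(O[Si](C(C)C)(C(C)C)C(C)C)c2c1C3(SCCCS3=O)C(C)OC2=O
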